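## Analysis of the target

The target is a 4,5-seco-guaianolide. A cycloheptane (C1, C5, C6, C7, C8, C9, C10) is cis-fused at C6–C7 to an α-methylene-γ-butyrolactone (O–C6, C7–C11, C11=C13, C12=O). C10 carries a methyl (C14), C1 carries a hydroxyl and a (3S)-3-hydroxybutanoyl chain (C2 ketone, C3, C4 carbinol, C15), and the C5 oxygen carries an (S)-2-methylbutanoate. Six ring stereocenters are contiguous (C9, C10, C1, C5, C6, C7); C4 and the ester α-carbon make eight. On one face (called β here) lie the C5 and C9 oxygens and the C1 acyl chain; on the other (α) lie the C1 hydroxyl, the C10 methyl and both lactone bonds, so the ring oxygens alternate C9β, C1α, C5β, C6α. Sensitive groups are the α-methylene lactone (Michael acceptor), the tertiary α-ketol C1/C2 (acyl shifts), the β-hydroxy ketone C2–C4 (dehydration, retro-aldol) and the C9 hydroxyl, which is cis to the C2 carbonyl and will lactonise onto any acyl donor at C2. The hardest point is C1: its carbon substituent must stand cis to both neighbouring oxygens, whereas a nucleophile adding to a C1 ketone would enter trans to them. The strategy is tied to the array C5(O)–C1(OH)(C2=O)–C10. With C5 as a ketone this is the retron of an α-ketol rearrangement, which traces the bond C1–C10 back to a bond C5–C10 of a six-membered ring. That ring (C5–C10, methyl on C10, three-carbon unit on C7) is the p-menthane skeleton of carvone.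

## Retrosynthetic reasoning

Target 24 to boronate 22. The C9–O bond is made last, by oxidation of a C9–B bond, together with loss of the C1 silyl group (through 23). The C9 oxygen is hidden as a boronate because a free C9 hydroxyl, cis to C2, would attack a thioester at C2.

22 to 20 and 21. The bond C3–C4 is cut as an aldol between methyl ketone 20 and acetaldehyde 21. C1 is quaternary, so C3 is the only enolisable position; C4 has to be set under reagent control.

20 to 19. The bond C2–C3 is cut to thioester 19. A thioester survives the hydride and hydroboration steps that a C2 ketone would not, and it can be turned into a ketone by palladium-catalysed organozinc coupling beside a lactone and an ester.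

19 to 17. The bonds C9–B and C10–H are cut together to the C9=C10 alkene of 17. A syn hydroboration from the β face sets C9 and C10 in one step and in the relative sense the target needs (methyl trans to the C9 oxygen).

17 to 13 (through 16 and 14). Silyl ether, C5 ester and C5 carbinol are removed in turn. The C5 alcohol comes from the C5 ketone of 13 by hydride delivery from the C1 hydroxyl, which gives the trans diol.

13 to 11 (key disconnection). The bond C1–C10 is cut and C10 is reconnected to C5. This contracts the cycloheptenone to cyclohexenol 11, in which C5 is a tertiary carbinol carrying the two-carbon diazo thioester. In the forward direction oxidation gives α-keto thioester 12, and a 1,2-shift of C10 from C5 to the keto carbon makes the seven-membered ring, the C5 ketone and the C1 carbinol at once. The cut is placed here because it is the only one that creates C1 by chirality transfer and not by facial attack on a hindered carbonyl.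

11 to 6 and 10. The bond C5–C1 is cut: the lithiated diazo thioester 10 adds to ketone 6. The cis-fused lactone and the C6 oxygen of 6 direct the attack to the β face.

6 to 1 (through 4, 3, 2). The lactone C6–O bond is cut to keto acid 4 (α′-halogenation, then intramolecular displacement with inversion through 5). The acid carbon C12 is traced to the isopropenyl methyl of (R)-carvone 1, oxidised while the ring alkene is still protected as an enone.

10 to 7 and 8. The diazo thioester comes from bromoacetyl bromide 7 and ethanethiol 8 through 9.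

## Alternatives that were turned down

Alternative 1: Ring-closing metathesis (the textbook route). Cut C5=C6; a diene carrying a vinyl group on C1 and on C7 would be closed to cycloheptene A1, then epoxidised and lactonised. Turned down because the key step sets no stereocenter. The open-chain precursor must already hold the C1 quaternary carbinol and the C9/C10 pair, each made by separate aldol or addition steps, so about ten steps precede ring closure. Metathesis next to a fully substituted carbinol with an acrylate in the molecule is also slow and unselective.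

Alternative 2: One-carbon ring expansion of the silyl dienol ether of 1 (cyclopropanation, then oxidative opening; Saegusa–Ito type). This inserts C5 between C1 and C6 and gives cross-conjugated dienone A2, with C1 as the ketone. Both enones could be epoxidised trans to the C7 substituent, and a C12 carboxylate could open the C5–C6 epoxide at C6 to give the lactone. Turned down because the side chain must then add to the C1 ketone cis to both neighbouring oxygens, while nucleophiles add anti to α-epoxides and α-alkoxy groups, giving the wrong C1 epimer. Correcting it by oxidative transposition costs five or more extra steps.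

Alternative 3: Oxidopyrylium [5+2] cycloaddition with a propenyl ether. It would form the C1–C10 and C8–C9 bonds and give oxabicycle A3 with the C1 oxygen, C9 and C10 in place. Turned down because there is no reliable absolute control (A3 would be racemic). The C8–O bond must also be cleaved reductively, which opens the bicycle before C6 and C7 are functionalised, so the facial bias is lost exactly where it is needed.

Key step: step 8

Assumption: atom numbers C1–C15 are those defined in the analysis, and the Ipc2BCl antipode is chosen to send the methyl ketone enolate to the Re face of acetaldehyde.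

## Route

Step 1
Reactants: 1 (R)-carvone
Product: 2 (5R)-5-(3-chloroprop-1-en-2-yl)-2-methylcyclohex-2-en-1-one
Conditions: Ca(OCl)2, solid CO2, CH2Cl2/H2O, 0 °C
Reagents that add atoms: calcium hypochlorite, [Ca+2].[O-]Cl.[O-]Cl (gives hypochlorous acid, OCl, in the flask)
Why: Ene-type allylic chlorination; only the electron-rich isopropenyl alkene reacts because the ring alkene is deactivated as an enone. C7 is not touched.

Step 2
Reactants: 2 allylic chloride
Product: 3 2-[(1R)-4-methyl-5-oxocyclohex-3-en-1-yl]prop-2-enal
Conditions: NMO, NaI (cat.), NaHCO3, MeCN, 50 °C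
Reagents that add atoms: N-methylmorpholine N-oxide, C[N+]1([O-])CCOCC1
Why: Ganem oxidation (Kornblum type): the N-oxide is O-alkylated by the allylic halide and base-induced loss of the amine gives the enal.

Step 3
Reactants: 3 enal
Product: 4 2-[(1R)-4-methyl-5-oxocyclohex-3-en-1-yl]prop-2-enoic acid
Conditions: NaClO2, NaH2PO4, 2-methylbut-2-ene, t-BuOH/H2O, 0 °C to rt
Reagents that add atoms: sodium chlorite, [Na+].[O-]Cl=O
Why: Pinnick oxidation; chlorous acid oxidises only the aldehyde and the alkene scavenger removes hypochlorous acid.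

Step 4
Reactants: 4 keto acid
Product: 6 (3aS,7aR)-6-methyl-3-methylidene-3a,4-dihydro-1-benzofuran-2,7(3H,7aH)-dione, via iodo keto acid 5 (not isolated)
Conditions: LiN(iPr)2 (2.2 equiv), THF, −78 °C; I2, −78 °C to rt
Reagents that add atoms: none
Why: The kinetic α′ enolate (carboxylate as spectator) is iodinated at C6 and the carboxylate displaces iodide intramolecularly (SN2). Only the iodide trans to the side chain can be displaced, so inversion gives the cis-fused lactone with C6–O on the face of C7–C11; the cis iodide equilibrates by iodide exchange or enolisation.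

Step 5
Reactants: 7 bromoacetyl bromide; 8 ethanethiol
Product: 9 S-ethyl 2-bromoethanethioate
Conditions: pyridine, CH2Cl2, 0 °C
Reagents that add atoms: none
Why: Acylation of the thiol at the acyl bromide, which is much faster than substitution at the CH2Br carbon.

Step 6
Reactants: 9 S-ethyl 2-bromoethanethioate
Product: 10 S-ethyl 2-diazoethanethioate
Conditions: TsNHNHTs, DBU, THF, 0 °C
Reagents that add atoms: N,N'-ditosylhydrazine, Cc1ccc(cc1)S(=O)(=O)NNS(=O)(=O)c1ccc(C)cc1
Why: N-alkylation of the hydrazine and base-induced loss of two sulfinate groups gives the diazo compound (diazoacetate synthesis from bromoacetates).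

Step 7
Reactants: 6 lactone ketone; 10 S-ethyl 2-diazoethanethioate
Product: 11 S-ethyl 2-diazo-2-[(3aS,7R,7aR)-7-hydroxy-6-methyl-3-methylidene-2-oxo-2,3,3a,4,7,7a-hexahydro-1-benzofuran-7-yl]ethanethioate
Conditions: LiN(iPr)2, THF, −90 °C; then 6; AcOH, −90 °C
Reagents that add atoms: none
Why: Aldol-type addition of the lithiated diazo thioester to the ketone. Attack on the convex β face, anti to the C6 oxygen (Felkin–Anh), puts the new C–C bond β and the hydroxyl α.

Step 8
Reactants: 11 diazo adduct
Product: 13 S-ethyl (3aS,7S,8aR)-7-hydroxy-6-methyl-3-methylidene-2,8-dioxo-3,3a,4,7,8,8a-hexahydro-2H-cyclohepta[b]furan-7-carbothioate, via keto thioester 12 (not isolated)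
Conditions: dimethyldioxirane (1.05 equiv), acetone/CH2Cl2, −40 °C; then Zn(OTf)2 (20 mol %), 4 Å MS, CH2Cl2, 0 °C to rt
Reagents that add atoms: dimethyldioxirane, CC1(C)OO1
Why: Dimethyldioxirane transfers oxygen to the diazo carbon with loss of N2 to give the vicinal keto thioester 12; this oxidation is faster than epoxidation of the trisubstituted alkene. Zn(OTf)2 then binds the tertiary hydroxyl and the adjacent keto oxygen in a five-membered chelate, and the ring bond C5–C10, which stands perpendicular to the chelate, migrates with its electron pair from C5 to the keto carbon while C5 becomes a ketone: an α-ketol (acyloin) rearrangement. The closest known reaction type is the Lewis acid catalysed α-ketol rearrangement of tertiary β-hydroxy α-keto esters to α-hydroxy β-keto esters and its ring-enlarging variants on 1-acylcycloalkanols. No ring is closed by cyclisation; the cycloheptene arises by one-carbon ring enlargement, the former keto carbon being inserted between C5 and C10 as C1. The only new stereocenter is C1, fixed by chirality transfer from C5 of 11 (destroyed in the step): in the chelate the alkenyl carbon can reach only one face of the keto group, which places the C1 oxygen α and the thioester β. The step needs migration of C10 and not of C6; C10 is an alkenyl carbon of high migratory aptitude, while C6 carries the electron-withdrawing lactone oxygen. It also needs the chelated and not the open rotamer, which the bidentate Lewis acid in a non-coordinating solvent secures. The driving force is the change from a vicinal dicarbonyl to a β-dicarbonyl array.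

Step 9
Reactants: 13 ring-expanded keto thioester
Product: 14 S-ethyl (3aS,7S,8S,8aR)-7,8-dihydroxy-6-methyl-3-methylidene-2-oxo-3,3a,4,7,8,8a-hexahydro-2H-cyclohepta[b]furan-7-carbothioate
Conditions: Me4NBH(OAc)3, MeCN/AcOH, −20 °C
Reagents that add atoms: none
Why: Hydroxyl-directed reduction (Evans–Saksena type): the borohydride is bound to the C1 oxygen and delivers hydride to the α face of the C5 ketone, giving the trans diol (C5–OH β). Thioester, lactone and alkenes do not react.

Step 10
Reactants: 14 diol; 15 (2S)-2-methylbutanoic anhydride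
Product: 16 (3aS,7S,8S,8aR)-7-[(ethylsulfanyl)carbonyl]-7-hydroxy-6-methyl-3-methylidene-2-oxo-3,3a,4,7,8,8a-hexahydro-2H-cyclohepta[b]furan-8-yl (2S)-2-methylbutanoate
Conditions: DMAP (cat.), Et3N, CH2Cl2, 0 °C to rt
Reagents that add atoms: none
Why: DMAP-catalysed acylation of the only secondary alcohol; the tertiary C1 hydroxyl does not react, and the anhydride avoids a ketene pathway that would erode the α-stereocenter of the acyl group.

Step 11
Reactants: 16 hydroxy ester
Product: 17 the C1 trimethylsilyl ether of 16
Conditions: TMSOTf, 2,6-lutidine, CH2Cl2, −78 to 0 °C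
Reagents that add atoms: trimethylsilyl trifluoromethanesulfonate, C[Si](C)(C)OS(=O)(=O)C(F)(F)F
Why: Silylation of the tertiary alcohol; the silyl ether shields the α face for step 12 and keeps the hydroxyl out of the enolisation in step 14.

Step 12
Reactants: 17 silyl ether
Product: 19 the C9 pinacol boronate (boron β at C9, hydrogen β and methyl α at C10), via monoalkylborane 18 (not isolated)
Conditions: BH3·SMe2 (1.2 equiv), THF, −10 to 0 °C; then pinacol, rt
Reagents that add atoms: borane–dimethyl sulfide, [BH3-][S+](C)C; pinacol, CC(C)(O)C(C)(C)O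
Why: Hydroboration (syn, anti-Markovnikov): boron goes to the less substituted C9 and hydrogen to C10 from the same β face, opposite the C1 silyl ether and the cis-fused lactone, which sets C9 and C10 together. Pinacol turns the alkylborane into a stable boronate that masks the C9 oxygen until C2 is a ketone.

Step 13
Reactants: 19 boronate thioester
Product: 20 the C1 methyl ketone (acetyl in place of the thioester)
Conditions: MeZnI, PdCl2(PPh3)2 (10 mol %), toluene/THF, rt
Reagents that add atoms: methylzinc iodide, C[Zn]I
Why: Fukuyama coupling: zerovalent palladium inserts into the C–S bond, zinc transfers methyl and reductive elimination gives the ketone. Lactone, ester, silyl ether and boronate are not attacked by the organozinc.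

Step 14
Reactants: 20 methyl ketone; 21 acetaldehyde
Product: 22 the (4S)-β-hydroxy ketone (3-hydroxybutanoyl chain on C1)
Conditions: Ipc2BCl (the antipode that gives the 4S configuration), Et3N, Et2O, 0 °C; then 21, −78 to −20 °C; MeOH, pH 7 buffer
Reagents that add atoms: none
Why: Reagent-controlled boron aldol (Paterson aldol) at C3, the only enolisable position. The isopinocampheyl groups direct the enolate to the Re face of 21 and set C4 as S.

Step 15
Reactants: 22 boronate aldol
Product: 24 target (CNP0291806.1), via silyl ether alcohol 23 (not isolated)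
Conditions: NaBO3·4H2O, THF/H2O, 0 °C to rt; then citric acid, MeOH, rt
Reagents that add atoms: sodium perborate, [Na+].[O-]OB=O
Why: Oxidation of the C–B bond with retention gives the C9 hydroxyl (β); mild acid then removes the trimethylsilyl group. Perborate is mild enough for the esters and the β-hydroxy ketone.

## Compound list

1 | (R)-(−)-carvone, (5R)-2-methyl-5-(prop-1-en-2-yl)cyclohex-2-en-1-one | CC1=CC[C@H](CC1=O)C(C)=C | starting material
2 | (5R)-5-(3-chloroprop-1-en-2-yl)-2-methylcyclohex-2-en-1-one | CC1=CC[C@H](CC1=O)C(=C)CCl | intermediate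
3 | 2-[(1R)-4-methyl-5-oxocyclohex-3-en-1-yl]prop-2-enal | CC1=CC[C@H](CC1=O)C(=C)C=O | intermediate
4 | 2-[(1R)-4-methyl-5-oxocyclohex-3-en-1-yl]prop-2-enoic acid | CC1=CC[C@H](CC1=O)C(=C)C(=O)O | intermediate
5 | 2-[(1S,6S)-6-iodo-4-methyl-5-oxocyclohex-3-en-1-yl]prop-2-enoic acid (iodide trans to the side chain; present as lithium carboxylate) | CC1=CC[C@H]([C@H](I)C1=O)C(=C)C(=O)O | intermediate (not isolated)
6 | (3aS,7aR)-6-methyl-3-methylidene-3a,4-dihydro-1-benzofuran-2,7(3H,7aH)-dione | C=C1C(=O)O[C@@H]2[C@H]1CC=C(C)C2=O | intermediate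
7 | bromoacetyl bromide | BrCC(Br)=O | starting material
8 | ethanethiol | CCS | starting material
9 | S-ethyl 2-bromoethanethioate | CCSC(=O)CBr | intermediate
10 | S-ethyl 2-diazoethanethioate | CCSC(=O)C=[N+]=[N-] | intermediate
11 | S-ethyl 2-diazo-2-[(3aS,7R,7aR)-7-hydroxy-6-methyl-3-methylidene-2-oxo-2,3,3a,4,7,7a-hexahydro-1-benzofuran-7-yl]ethanethioate | C=C1C(=O)O[C@@H]2[C@H]1CC=C(C)[C@@]2(O)C(=[N+]=[N-])C(=O)SCC | intermediate
12 | S-ethyl 2-[(3aS,7S,7aR)-7-hydroxy-6-methyl-3-methylidene-2-oxo-2,3,3a,4,7,7a-hexahydro-1-benzofuran-7-yl]-2-oxoethanethioate | C=C1C(=O)O[C@@H]2[C@H]1CC=C(C)[C@@]2(O)C(=O)C(=O)SCC | intermediate (not isolated)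
13 | S-ethyl (3aS,7S,8aR)-7-hydroxy-6-methyl-3-methylidene-2,8-dioxo-3,3a,4,7,8,8a-hexahydro-2H-cyclohepta[b]furan-7-carbothioate | C=C1C(=O)O[C@@H]2[C@H]1CC=C(C)[C@@](O)(C(=O)SCC)C2=O | intermediate
14 | S-ethyl (3aS,7S,8S,8aR)-7,8-dihydroxy-6-methyl-3-methylidene-2-oxo-3,3a,4,7,8,8a-hexahydro-2H-cyclohepta[b]furan-7-carbothioate | C=C1C(=O)O[C@@H]2[C@H]1CC=C(C)[C@@](O)(C(=O)SCC)[C@H]2O | intermediate
15 | (2S)-2-methylbutanoic anhydride | CC[C@H](C)C(=O)OC(=O)[C@@H](C)CC | starting material
16 | (3aS,7S,8S,8aR)-7-[(ethylsulfanyl)carbonyl]-7-hydroxy-6-methyl-3-methylidene-2-oxo-3,3a,4,7,8,8a-hexahydro-2H-cyclohepta[b]furan-8-yl (2S)-2-methylbutanoate | C=C1C(=O)O[C@@H]2[C@H]1CC=C(C)[C@@](O)(C(=O)SCC)[C@H]2OC(=O)[C@@H](C)CC | intermediate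
17 | (3aS,7S,8S,8aR)-7-[(ethylsulfanyl)carbonyl]-6-methyl-3-methylidene-2-oxo-7-[(trimethylsilyl)oxy]-3,3a,4,7,8,8a-hexahydro-2H-cyclohepta[b]furan-8-yl (2S)-2-methylbutanoate | C=C1C(=O)O[C@@H]2[C@H]1CC=C(C)[C@@](O[Si](C)(C)C)(C(=O)SCC)[C@H]2OC(=O)[C@@H](C)CC | intermediate
18 | C9 monoalkylborane of 17 (BH2 β at C9, methyl α at C10) | C=C1C(=O)O[C@@H]2[C@H]1C[C@@H]([BH2])[C@H](C)[C@@](O[Si](C)(C)C)(C(=O)SCC)[C@H]2OC(=O)[C@@H](C)CC | intermediate (not isolated)
19 | (3aS,5R,6S,7S,8S,8aR)-7-[(ethylsulfanyl)carbonyl]-6-methyl-3-methylidene-2-oxo-5-(4,4,5,5-tetramethyl-1,3,2-dioxaborolan-2-yl)-7-[(trimethylsilyl)oxy]octahydro-2H-cyclohepta[b]furan-8-yl (2S)-2-methylbutanoate | C=C1C(=O)O[C@@H]2[C@H]1C[C@@H](B3OC(C)(C)C(C)(C)O3)[C@H](C)[C@@](O[Si](C)(C)C)(C(=O)SCC)[C@H]2OC(=O)[C@@H](C)CC | intermediate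
20 | (3aS,5R,6S,7S,8S,8aR)-7-acetyl-6-methyl-3-methylidene-2-oxo-5-(4,4,5,5-tetramethyl-1,3,2-dioxaborolan-2-yl)-7-[(trimethylsilyl)oxy]octahydro-2H-cyclohepta[b]furan-8-yl (2S)-2-methylbutanoate | C=C1C(=O)O[C@@H]2[C@H]1C[C@@H](B3OC(C)(C)C(C)(C)O3)[C@H](C)[C@@](O[Si](C)(C)C)(C(C)=O)[C@H]2OC(=O)[C@@H](C)CC | intermediate
21 | acetaldehyde | CC=O | starting material
22 | (3aS,5R,6S,7S,8S,8aR)-7-[(3S)-3-hydroxybutanoyl]-6-methyl-3-methylidene-2-oxo-5-(4,4,5,5-tetramethyl-1,3,2-dioxaborolan-2-yl)-7-[(trimethylsilyl)oxy]octahydro-2H-cyclohepta[b]furan-8-yl (2S)-2-methylbutanoate | C=C1C(=O)O[C@@H]2[C@H]1C[C@@H](B3OC(C)(C)C(C)(C)O3)[C@H](C)[C@@](O[Si](C)(C)C)(C(=O)C[C@H](C)O)[C@H]2OC(=O)[C@@H](C)CC | intermediate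
23 | (3aS,5R,6S,7S,8S,8aR)-5-hydroxy-7-[(3S)-3-hydroxybutanoyl]-6-methyl-3-methylidene-2-oxo-7-[(trimethylsilyl)oxy]octahydro-2H-cyclohepta[b]furan-8-yl (2S)-2-methylbutanoate | C=C1C(=O)O[C@@H]2[C@H]1C[C@@H](O)[C@H](C)[C@@](O[Si](C)(C)C)(C(=O)C[C@H](C)O)[C@H]2OC(=O)[C@@H](C)CC | intermediate (not isolated)
24 | (3aS,5R,6S,7S,8S,8aR)-5,7-dihydroxy-7-[(3S)-3-hydroxybutanoyl]-6-methyl-3-methylidene-2-oxooctahydro-2H-cyclohepta[b]furan-8-yl (2S)-2-methylbutanoate (CNP0291806.1) | C=C1C(=O)O[C@@H]2[C@H]1C[C@@H](O)[C@H](C)[C@@](O)(C(=O)C[C@H](C)O)[C@H]2OC(=O)[C@@H](C)CC | target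

## Step count and least certain steps

Total: 15 steps. Longest linear sequence: 13 steps (steps 1–4 and 7–15, from 1); steps 5 and 6 prepare 10.

Step 8 (key step). Most likely failures: migration of C6 in place of C10, reaction through the non-chelated rotamer (which would give the C1 epimer), ionisation of the tertiary allylic alcohol by the Lewis acid, or a further acyl shift in the product. Fallback, from 11 back to 13: decomposition of 11 with Rh2(OAc)4 gives a divalent rhodium carbenoid that undergoes the well-precedented 1,2-alkenyl shift to the β-keto thioester F1. Its potassium enolate is then hydroxylated at C1 with a (camphorsulfonyl)oxaziridine, the reagent antipode being chosen for the α-hydroxyl, and 13 is separated from its C1 epimer.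

Step 7. Most likely failures: proton transfer from the acidic C6–H of 6 to the lithiated diazo thioester, or its conjugate addition or dipolar cycloaddition to the α-methylene lactone. Fallback, from 4 back to 13, with the order of events changed: 10 is added to the lithium carboxylate of 4, where the acrylate is protected as carboxylate, to give the diazo carbinol acid F2. The sequence of step 8 then gives the ring-expanded keto acid F3. Enolisation of F3 is possible only towards C6, and iodination with carboxylate displacement as in step 4 closes the lactone to 13.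

Step 4. Most likely failure: loss of HI from 5 towards a dienone and aromatisation, faster than the intramolecular displacement. Fallback, from 4 back to 6: hydroxylation of the dianion of 4 with 2-(phenylsulfonyl)-3-phenyloxaziridine gives the trans hydroxy acid F4, and Mitsunobu lactonisation (PPh3, DIAD) closes the lactone with inversion at C6 to 6.

Step 12. Most likely failures: poor facial selectivity at the C9=C10 alkene, and competing reduction or hydroboration of the α-methylene lactone. Fallback, from 17 back to 24: epoxidation of the electron-rich alkene with mCPBA from the β face gives the epoxide F5. Reductive opening with Cp2TiCl (trivalent titanium, made from Cp2TiCl2 and Mn) and 1,4-cyclohexadiene (Nugent–RajanBabu) gives the C9 alcohol F6; the C10 epimers are separated here. Et3SiOTf gives the triethylsilyl ether F7. The chemistry of steps 13 and 14 then gives the methyl ketone F8 and the aldol F9, and HF·pyridine removes both silyl groups to give 24.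

Step 14. Most likely failure: low facial selectivity at C4 if the reagent and the C1 stereocenter are mismatched. Fallback, from 20 back to 22: aldol with (c-C6H11)2BCl and acetaldehyde gives 22 together with its C4 epimer F10. Dess–Martin oxidation of the mixture gives the diketone F11, and transfer hydrogenation with the appropriate RuCl(p-cymene)(TsDPEN) enantiomer and HCO2H/Et3N (Noyori) reduces the unhindered C4 carbonyl to the (S) carbinol 22.

## Further compounds

F1 | step 8 | S-ethyl (3aS,8aR)-6-methyl-3-methylidene-2,8-dioxo-3,3a,4,7,8,8a-hexahydro-2H-cyclohepta[b]furan-7-carbothioate (C1 epimers, enolisable) | C=C1C(=O)O[C@@H]2[C@H]1CC=C(C)C(C(=O)SCC)C2=O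
F2 | step 7 | diazo carbinol acid: 2-{(1R)-5-[1-diazo-2-(ethylsulfanyl)-2-oxoethyl]-5-hydroxy-4-methylcyclohex-3-en-1-yl}prop-2-enoic acid (hydroxyl cis to the side chain) | CC1=CC[C@H](C[C@]1(O)C(=[N+]=[N-])C(=O)SCC)C(=C)C(=O)O
F3 | step 7 | ring-expanded keto acid: 2-{(1R)-5-[(ethylsulfanyl)carbonyl]-5-hydroxy-4-methyl-6-oxocyclohept-3-en-1-yl}prop-2-enoic acid (C1 configured as in 13) | CC1=CC[C@H](CC(=O)[C@]1(O)C(=O)SCC)C(=C)C(=O)O
F4 | step 4 | 2-[(1S)-6-hydroxy-4-methyl-5-oxocyclohex-3-en-1-yl]prop-2-enoic acid (hydroxyl trans to the side chain) | CC1=CC[C@H]([C@H](O)C1=O)C(=C)C(=O)O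
F5 | step 12 | C9,C10 β-epoxide of 17 | C=C1C(=O)O[C@@H]2[C@H]1C[C@H]3O[C@@]3(C)[C@@](O[Si](C)(C)C)(C(=O)SCC)[C@H]2OC(=O)[C@@H](C)CC
F6 | step 12 | C9 β-alcohol (C10 methyl α) with C1 silyl ether and thioester | C=C1C(=O)O[C@@H]2[C@H]1C[C@@H](O)[C@H](C)[C@@](O[Si](C)(C)C)(C(=O)SCC)[C@H]2OC(=O)[C@@H](C)CC
F7 | step 12 | C9 triethylsilyl ether of F6 | C=C1C(=O)O[C@@H]2[C@H]1C[C@@H](O[Si](CC)(CC)CC)[C@H](C)[C@@](O[Si](C)(C)C)(C(=O)SCC)[C@H]2OC(=O)[C@@H](C)CC
F8 | step 12 | C1 methyl ketone from F7 | C=C1C(=O)O[C@@H]2[C@H]1C[C@@H](O[Si](CC)(CC)CC)[C@H](C)[C@@](O[Si](C)(C)C)(C(C)=O)[C@H]2OC(=O)[C@@H](C)CC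
F9 | step 12 | (4S) aldol from F8, bis-silyl ether of 24 | C=C1C(=O)O[C@@H]2[C@H]1C[C@@H](O[Si](CC)(CC)CC)[C@H](C)[C@@](O[Si](C)(C)C)(C(=O)C[C@H](C)O)[C@H]2OC(=O)[C@@H](C)CC
F10 | step 14 | (4R) epimer of 22 | C=C1C(=O)O[C@@H]2[C@H]1C[C@@H](B3OC(C)(C)C(C)(C)O3)[C@H](C)[C@@](O[Si](C)(C)C)(C(=O)C[C@@H](C)O)[C@H]2OC(=O)[C@@H](C)CC
F11 | step 14 | C2,C4 diketone (3-oxobutanoyl chain on C1) | C=C1C(=O)O[C@@H]2[C@H]1C[C@@H](B3OC(C)(C)C(C)(C)O3)[C@H](C)[C@@](O[Si](C)(C)C)(C(=O)CC(C)=O)[C@H]2OC(=O)[C@@H](C)CC
A1 | alternative 1 | cycloheptene from ring-closing metathesis (C5=C6 alkene, C1 acetyl carbinol, C9 silyl ether, C10 methyl, C7 acrylate; configured as in the target) | COC(=O)C(=C)[C@@H]1C[C@@H](O[Si](C)(C)C(C)(C)C)[C@H](C)[C@@](O)(C(C)=O)C=C1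
A2 | alternative 2 | (5R)-2-methyl-5-(prop-1-en-2-yl)cyclohepta-2,6-dien-1-one | CC1=CC[C@H](C=CC1=O)C(C)=C
A3 | alternative 3 | 8-oxabicyclo[3.2.1]oct-3-en-2-one cycloadduct (bridge oxygen on C1 and C8, C5 ketone, C9 ethoxy, C10 methyl; drawn as the needed enantiomer) | O=C1C=C[C@@H]2O[C@@]1(C(=C)C[C@H](C)O[Si](C)(C)C(C)(C)C)[C@@H](C)[C@@H]2OCC
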